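**Strategy.** Ring B of the target (O5, C6, C7, C8, C8a, C4a; pyrano[3,2-b]pyran numbering) is treated as a branched deoxy-sugar pyranone. Acetaldehyde supplies O5, C6 and its methyl; a four-carbon bis(silyloxy)diene ester supplies C7, C8, C8a, C4a and the future lactone carbon C4. One catalytic asymmetric oxa-Diels–Alder-type cyclocondensation (Mukaiyama aldol, then cyclodehydration) forms C6–C7 and O5–C4a and gives a 6-carbethoxy-2,3-dihydro-4H-pyran-4-one with a single stereocentre. That centre is relayed around the ring: trans hydroxylation (C7), axial cuprate methylation (C4a), epoxide rearrangement and axial hydride delivery (C8, C8a), then Dieckmann closure of lactone ring A and convex-face hydrogenation (C3, C4).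

Key step: step 2

Remark: locants in the text follow the pyrano[3,2-b]pyran numbering of the target (O1, C2, C3, C4, C4a, O5, C6, C7, C8, C8a); (R)-BINOL is assumed to direct addition to the Re face of acetaldehyde, and its antipode would be used if the sense proves opposite.

**Step 1**
Reactants: 1 ethyl 2,4-dioxopentanoate
Product: 2 ethyl (2Z)-2,4-bis[(trimethylsilyl)oxy]penta-2,4-dienoate
Conditions: TMSOTf (2.2 equiv), Et3N, Et2O, 0 °C to rt
Reagents that add atoms: trimethylsilyl trifluoromethanesulfonate (TMSOTf), C[Si](C)(C)OS(=O)(=O)C(F)(F)F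
Why: Double O-silylation (silyl enol ether formation) of the enolised 2,4-dioxo ester should give the 2,4-bis(silyloxy)diene, with the C2=C3 bond Z from the chelated enol and the terminal enol ether formed at the methyl ketone, the only remaining enolisable site.

**Step 2**
Reactants: 2 ethyl (2Z)-2,4-bis[(trimethylsilyl)oxy]penta-2,4-dienoate; 3 acetaldehyde
Product: 5 ethyl (2S)-2-methyl-4-oxo-3,4-dihydro-2H-pyran-6-carboxylate, via silylated aldol adduct 4 (not isolated)
Conditions: (R)-BINOL (20 mol%), Ti(OiPr)4 (10 mol%), 4 Å MS, Et2O, −20 °C; then TFA, CH2Cl2, 0 °C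
Reagents that add atoms: none
Why: The BINOL–titanium Lewis acid (tetravalent titanium) activates acetaldehyde and the terminal CH2 of the diene adds to its Re face through an open Mukaiyama aldol transition state, forming C6–C7 and, after silyl transfer, adduct 4; TFA then unmasks the 2-oxo ester, the C6 hydroxyl adds to that carbonyl and water is lost, forming O5–C4a. The closest known reaction type is the chiral-Lewis-acid-catalysed cyclocondensation of aldehydes with 1,3-dioxygenated dienes (stepwise oxa-Diels–Alder) to 2,3-dihydro-4H-pyran-4-ones. Ring B closes by 6-exo-trig hemiketalisation followed by dehydration to the vinylogous ester. The only new stereocentre, C6 (S), is set by the chiral catalyst (reagent control, Re-face attack). The step needs regioselectivity, secured because the methyl-ketone-derived enol ether is the electron-rich terminus while the other enol ether is deactivated by the ester and because only the 2-oxo carbonyl can give a six-membered ring, and enantioselectivity, which rests on the catalyst.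

**Step 3**
Reactants: 5 ethyl (2S)-2-methyl-4-oxo-3,4-dihydro-2H-pyran-6-carboxylate
Product: 7 ethyl (2S,3S)-3-hydroxy-2-methyl-4-oxo-3,4-dihydro-2H-pyran-6-carboxylate, via lithium dienolate 6 (not isolated)
Conditions: LiN(SiMe3)2, THF, −78 °C; 2-(phenylsulfonyl)-3-phenyloxaziridine, −78 °C; aq. NH4Cl
Reagents that add atoms: 2-(phenylsulfonyl)-3-phenyloxaziridine, O=S(=O)(c1ccccc1)N1OC1c1ccccc1
Why: Kinetic enolisation at C7 followed by enolate oxidation with the N-sulfonyloxaziridine should deliver oxygen to the face opposite the adjacent C6 methyl (1,2-induction in the nearly planar dienolate), setting the trans C7 stereocentre.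

**Step 4**
Reactants: 7 ethyl (2S,3S)-3-hydroxy-2-methyl-4-oxo-3,4-dihydro-2H-pyran-6-carboxylate
Product: 8 ethyl (2S,3S)-3-(benzyloxy)-2-methyl-4-oxo-3,4-dihydro-2H-pyran-6-carboxylate
Conditions: BnOC(=NH)CCl3, TfOH (5 mol%), CH2Cl2–cyclohexane, 0 °C to rt
Reagents that add atoms: benzyl 2,2,2-trichloroacetimidate, N=C(OCc1ccccc1)C(Cl)(Cl)Cl
Why: Acid-catalysed O-benzylation with the trichloroacetimidate protects the C7 hydroxyl without base, so the epimerisable α-oxygenated ketone is not disturbed.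

**Step 5**
Reactants: 8 ethyl (2S,3S)-3-(benzyloxy)-2-methyl-4-oxo-3,4-dihydro-2H-pyran-6-carboxylate
Product: 10 ethyl (2S,5S,6S)-5-(benzyloxy)-2,6-dimethyl-4-{[(trifluoromethyl)sulfonyl]oxy}-5,6-dihydro-2H-pyran-2-carboxylate, via lithium enolate 9 (not isolated)
Conditions: Me2CuLi, Et2O, −78 °C; then PhNTf2, THF, −78 to 0 °C; aq. NH4Cl
Reagents that add atoms: lithium dimethylcuprate (Me2CuLi), [Li+].C[Cu-]C; N-phenylbis(trifluoromethanesulfonimide) (PhNTf2), O=S(=O)(N(c1ccccc1)S(=O)(=O)C(F)(F)F)C(F)(F)F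
Why: Cuprate conjugate addition to the vinylogous ester should occur by axial attack anti to the C6 methyl (2,6-trans rule for dihydropyranones), creating the quaternary C4a with an axial methyl and an equatorial ester, and the regiodefined enolate is trapped as its enol triflate.

**Step 6**
Reactants: 10 ethyl (2S,5S,6S)-5-(benzyloxy)-2,6-dimethyl-4-{[(trifluoromethyl)sulfonyl]oxy}-5,6-dihydro-2H-pyran-2-carboxylate
Product: 11 ethyl (2S,5R,6S)-5-(benzyloxy)-2,4,6-trimethyl-5,6-dihydro-2H-pyran-2-carboxylate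
Conditions: MeZnCl, Pd(PPh3)4 (5 mol%), THF, 50 °C
Reagents that add atoms: methylzinc chloride (MeZnCl), C[Zn]Cl
Why: Negishi cross-coupling of the enol triflate with MeZnCl under zerovalent palladium catalysis replaces the triflate by the C8 methyl with retention of the alkene position.

**Step 7**
Reactants: 11 ethyl (2S,5R,6S)-5-(benzyloxy)-2,4,6-trimethyl-5,6-dihydro-2H-pyran-2-carboxylate
Product: 12 ethyl (1R,2S,4S,5S,6R)-5-(benzyloxy)-2,4,6-trimethyl-3,7-dioxabicyclo[4.1.0]heptane-2-carboxylate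
Conditions: mCPBA, CH2Cl2, 0 °C
Reagents that add atoms: 3-chloroperoxybenzoic acid (mCPBA), O=C(OO)c1cccc(Cl)c1
Why: Prilezhaev epoxidation of the trisubstituted alkene is expected anti to the pseudoaxial C4a methyl, and the facial outcome is not critical because both epoxides converge in step 8.

**Step 8**
Reactants: 12 ethyl (1R,2S,4S,5S,6R)-5-(benzyloxy)-2,4,6-trimethyl-3,7-dioxabicyclo[4.1.0]heptane-2-carboxylate
Product: 13 ethyl (2S,4R,5R,6S)-5-(benzyloxy)-2,4,6-trimethyl-3-oxooxane-2-carboxylate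
Conditions: BF3·OEt2 (20 mol%), CH2Cl2, −78 °C
Reagents that add atoms: none
Why: Meinwald rearrangement: Lewis-acid opening at the tertiary C8 and 1,2-hydride shift from C8a gives the C8a ketone, the competing ring-contracting shift of C4a being disfavoured by its oxygen and ester substituents, and the C8 methyl ends equatorial (hydride migrates anti to the departing oxygen; the centre is also epimerisable α to the ketone).

**Step 9**
Reactants: 13 ethyl (2S,4R,5R,6S)-5-(benzyloxy)-2,4,6-trimethyl-3-oxooxane-2-carboxylate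
Product: 14 ethyl (2S,3S,4S,5R,6S)-5-(benzyloxy)-3-hydroxy-2,4,6-trimethyloxane-2-carboxylate
Conditions: NaBH4, MeOH, −40 °C
Reagents that add atoms: none
Why: Hydride reduction by axial attack on the face away from the axial C4a methyl should give the equatorial C8a alcohol.

**Step 10**
Reactants: 14 ethyl (2S,3S,4S,5R,6S)-5-(benzyloxy)-3-hydroxy-2,4,6-trimethyloxane-2-carboxylate
Product: 15 ethyl (2S,3S,4R,5R,6S)-5-(benzyloxy)-2,4,6-trimethyl-3-(propanoyloxy)oxane-2-carboxylate
Conditions: (EtCO)2O, Et3N, DMAP (cat.), CH2Cl2, rt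
Reagents that add atoms: propanoic anhydride, CCC(=O)OC(=O)CC
Why: DMAP-catalysed acylation (nucleophilic catalysis) esterifies the hindered equatorial C8a hydroxyl with the three carbons that become C2, C3 and the C3 methyl.

**Step 11**
Reactants: 15 ethyl (2S,3S,4R,5R,6S)-5-(benzyloxy)-2,4,6-trimethyl-3-(propanoyloxy)oxane-2-carboxylate
Product: 17 (4aS,6S,7R,8R,8aS)-7-(benzyloxy)-4-hydroxy-3,4a,6,8-tetramethyl-6,7,8,8a-tetrahydropyrano[3,2-b]pyran-2(4aH)-one, via lithium ester enolate 16 (not isolated)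
Conditions: LiN(SiMe3)2 (2.2 equiv), THF, −78 to 0 °C; then 1 M HCl
Reagents that add atoms: none
Why: Dieckmann condensation: the propanoate enolate attacks the adjacent equatorial ethyl ester (6-exo-trig, trans ring fusion possible because both groups are equatorial) and the stabilised β-keto lactone enolate drives the closure of ring A.

**Step 12**
Reactants: 17 (4aS,6S,7R,8R,8aS)-7-(benzyloxy)-4-hydroxy-3,4a,6,8-tetramethyl-6,7,8,8a-tetrahydropyrano[3,2-b]pyran-2(4aH)-one
Product: 18 (3R,4S,4aR,6S,7R,8R,8aS)-7-(benzyloxy)-4-hydroxy-3,4a,6,8-tetramethylhexahydropyrano[3,2-b]pyran-2(3H)-one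
Conditions: H2 (50 bar), Raney Ni, EtOAc, rt
Reagents that add atoms: none
Why: Heterogeneous hydrogenation adds both hydrogens cis to the enol C3=C4 bond from the face opposite the angular C4a methyl, which should set C3 (R) and C4 (S) with methyl and hydroxyl cis to that angular methyl, as in the all-cis reduction of 3-alkyl-4-hydroxy-5,6-dihydropyran-2-ones.

**Step 13**
Reactants: 18 (3R,4S,4aR,6S,7R,8R,8aS)-7-(benzyloxy)-4-hydroxy-3,4a,6,8-tetramethylhexahydropyrano[3,2-b]pyran-2(3H)-one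
Product: 19 (3R,4S,4aR,6S,7R,8R,8aS)-4,7-dihydroxy-3,4a,6,8-tetramethylhexahydropyrano[3,2-b]pyran-2(3H)-one
Conditions: H2 (1 bar), Pd/C, EtOAc, rt
Reagents that add atoms: none
Why: Hydrogenolysis of the benzyl ether over Pd/C frees the C7 hydroxyl without touching the lactone.

**Step 14**
Reactants: 20 hexan-2-one; 21 glyoxylic acid monohydrate
Product: 22 (2E)-4-oxooct-2-enoic acid
Conditions: pyrrolidine (cat.), AcOH, MeOH, 60 °C
Reagents that add atoms: none
Why: Amine-catalysed aldol condensation (enamine formed at the methyl side of the ketone) with glyoxylic acid and dehydration gives the conjugated keto acid as the thermodynamically favoured E isomer.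

**Step 15**
Reactants: 19 (3R,4S,4aR,6S,7R,8R,8aS)-4,7-dihydroxy-3,4a,6,8-tetramethylhexahydropyrano[3,2-b]pyran-2(3H)-one; 22 (2E)-4-oxooct-2-enoic acid
Product: 24 (3R,4S,4aR,6S,7R,8R,8aS)-4-hydroxy-3,4a,6,8-tetramethyl-2-oxooctahydropyrano[3,2-b]pyran-7-yl (2E)-4-oxooct-2-enoate (botcinin I), via mixed anhydride 23 (not isolated)
Conditions: MNBA (2-methyl-6-nitrobenzoic anhydride), Et3N, DMAP (cat.), CH2Cl2, 0 °C to rt
Reagents that add atoms: none
Why: Mixed-anhydride esterification with nucleophilic catalysis should acylate the C7 hydroxyl, flanked only by two CH(CH3) carbons, in preference to the C4 hydroxyl, which is shielded by the quaternary C4a and two cis methyl groups.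

**Compound list**

1 | ethyl 2,4-dioxopentanoate | CCOC(=O)C(=O)CC(C)=O | starting material
2 | ethyl (2Z)-2,4-bis[(trimethylsilyl)oxy]penta-2,4-dienoate | CCOC(=O)/C(O[Si](C)(C)C)=C/C(O[Si](C)(C)C)=C | intermediate
3 | acetaldehyde | CC=O | starting material
4 | ethyl (2Z,6S)-4-oxo-2,6-bis[(trimethylsilyl)oxy]hept-2-enoate (silylated aldol adduct) | CCOC(=O)/C(O[Si](C)(C)C)=C/C(=O)C[C@H](C)O[Si](C)(C)C | intermediate (not isolated)
5 | ethyl (2S)-2-methyl-4-oxo-3,4-dihydro-2H-pyran-6-carboxylate | CCOC(=O)C1=CC(=O)C[C@H](C)O1 | intermediate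
6 | lithium (2S)-6-(ethoxycarbonyl)-2-methyl-2H-pyran-4-olate (lithium dienolate) | CCOC(=O)C1=CC(O[Li])=C[C@H](C)O1 | intermediate (not isolated)
7 | ethyl (2S,3S)-3-hydroxy-2-methyl-4-oxo-3,4-dihydro-2H-pyran-6-carboxylate | CCOC(=O)C1=CC(=O)[C@@H](O)[C@H](C)O1 | intermediate
8 | ethyl (2S,3S)-3-(benzyloxy)-2-methyl-4-oxo-3,4-dihydro-2H-pyran-6-carboxylate | CCOC(=O)C1=CC(=O)[C@@H](OCc2ccccc2)[C@H](C)O1 | intermediate
9 | lithium (2S,5S,6S)-5-(benzyloxy)-2-(ethoxycarbonyl)-2,6-dimethyl-5,6-dihydro-2H-pyran-4-olate (lithium enolate) | CCOC(=O)[C@]1(C)C=C(O[Li])[C@@H](OCc2ccccc2)[C@H](C)O1 | intermediate (not isolated)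
10 | ethyl (2S,5S,6S)-5-(benzyloxy)-2,6-dimethyl-4-{[(trifluoromethyl)sulfonyl]oxy}-5,6-dihydro-2H-pyran-2-carboxylate | CCOC(=O)[C@]1(C)C=C(OS(=O)(=O)C(F)(F)F)[C@@H](OCc2ccccc2)[C@H](C)O1 | intermediate
11 | ethyl (2S,5R,6S)-5-(benzyloxy)-2,4,6-trimethyl-5,6-dihydro-2H-pyran-2-carboxylate | CCOC(=O)[C@]1(C)C=C(C)[C@@H](OCc2ccccc2)[C@H](C)O1 | intermediate
12 | ethyl (1R,2S,4S,5S,6R)-5-(benzyloxy)-2,4,6-trimethyl-3,7-dioxabicyclo[4.1.0]heptane-2-carboxylate | CCOC(=O)[C@]1(C)[C@@H]2O[C@]2(C)[C@@H](OCc3ccccc3)[C@H](C)O1 | intermediate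
13 | ethyl (2S,4R,5R,6S)-5-(benzyloxy)-2,4,6-trimethyl-3-oxooxane-2-carboxylate | CCOC(=O)[C@]1(C)C(=O)[C@H](C)[C@@H](OCc2ccccc2)[C@H](C)O1 | intermediate
14 | ethyl (2S,3S,4S,5R,6S)-5-(benzyloxy)-3-hydroxy-2,4,6-trimethyloxane-2-carboxylate | CCOC(=O)[C@]1(C)[C@@H](O)[C@H](C)[C@@H](OCc2ccccc2)[C@H](C)O1 | intermediate
15 | ethyl (2S,3S,4R,5R,6S)-5-(benzyloxy)-2,4,6-trimethyl-3-(propanoyloxy)oxane-2-carboxylate | CCOC(=O)[C@]1(C)[C@@H](OC(=O)CC)[C@H](C)[C@@H](OCc2ccccc2)[C@H](C)O1 | intermediate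
16 | lithium enolate of the propanoate ester of 15 (enolate geometry not defined) | CCOC(=O)[C@]1(C)[C@@H](OC(O[Li])=CC)[C@H](C)[C@@H](OCc2ccccc2)[C@H](C)O1 | intermediate (not isolated)
17 | (4aS,6S,7R,8R,8aS)-7-(benzyloxy)-4-hydroxy-3,4a,6,8-tetramethyl-6,7,8,8a-tetrahydropyrano[3,2-b]pyran-2(4aH)-one | c1ccccc1CO[C@@H]1[C@@H](C)[C@@H]2OC(=O)C(C)=C(O)[C@@]2(C)O[C@H]1C | intermediate
18 | (3R,4S,4aR,6S,7R,8R,8aS)-7-(benzyloxy)-4-hydroxy-3,4a,6,8-tetramethylhexahydropyrano[3,2-b]pyran-2(3H)-one | c1ccccc1CO[C@@H]1[C@@H](C)[C@@H]2OC(=O)[C@H](C)[C@H](O)[C@@]2(C)O[C@H]1C | intermediate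
19 | (3R,4S,4aR,6S,7R,8R,8aS)-4,7-dihydroxy-3,4a,6,8-tetramethylhexahydropyrano[3,2-b]pyran-2(3H)-one | O[C@@H]1[C@@H](C)[C@@H]2OC(=O)[C@H](C)[C@H](O)[C@@]2(C)O[C@H]1C | intermediate
20 | hexan-2-one | CCCCC(C)=O | starting material
21 | glyoxylic acid monohydrate | OC(O)C(=O)O | starting material
22 | (2E)-4-oxooct-2-enoic acid | CCCCC(=O)/C=C/C(=O)O | intermediate
23 | (2E)-4-oxooct-2-enoic 2-methyl-6-nitrobenzoic anhydride (mixed anhydride) | CCCCC(=O)/C=C/C(=O)OC(=O)c1c(C)cccc1[N+](=O)[O-] | intermediate (not isolated)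
24 | (3R,4S,4aR,6S,7R,8R,8aS)-4-hydroxy-3,4a,6,8-tetramethyl-2-oxooctahydropyrano[3,2-b]pyran-7-yl (2E)-4-oxooct-2-enoate (botcinin I) | CCCCC(=O)/C=C/C(=O)O[C@@H]1[C@@H](C)[C@@H]2OC(=O)[C@H](C)[C@H](O)[C@@]2(C)O[C@H]1C | target

**Summary**

Total step count: 15. Longest linear sequence: 14 steps (steps 1–13 and 15, from ethyl 2,4-dioxopentanoate).

Steps most likely to fail:

1. Step 2 (key step). The small aldehyde may be discriminated poorly by the chiral titanium catalyst, giving low enantiomeric purity, or acetaldehyde may self-condense before it is trapped. Fallback, setting out from acetaldehyde 3 and returning at 5: Brown allylboration with the Ipc2B(allyl) reagent made from (−)-α-pinene should give (2S)-pent-4-en-2-ol F1. Silylation with TBSCl and imidazole gives tert-butyldimethyl{[(2S)-pent-4-en-2-yl]oxy}silane F2. Wacker oxidation (PdCl2, CuCl, O2, DMF–H2O) gives (4S)-4-[(tert-butyldimethylsilyl)oxy]pentan-2-one F3. Claisen condensation of its kinetic lithium enolate (LiN(SiMe3)2, THF, −78 °C) with diethyl oxalate gives ethyl (6S)-6-[(tert-butyldimethylsilyl)oxy]-2,4-dioxoheptanoate F4. TFA in CH2Cl2 then removes the silyl group and cyclodehydrates to 5, where the route is rejoined; here the stereocentre comes from reagent-controlled allylboration and the two ring bonds form in separate operations.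

2. Step 12. The tetrasubstituted enol next to the quaternary C4a may resist hydrogenation or be reduced with poor facial selectivity.

3. Step 15. The two secondary hydroxyls may not be discriminated well enough (acylation at the C4 hydroxyl or double acylation), or the base may isomerise the keto-enoate. Fallback, setting out from 18 and returning at 24: TESOTf and 2,6-lutidine give (3R,4S,4aS,6S,7R,8R,8aS)-7-(benzyloxy)-3,4a,6,8-tetramethyl-4-[(triethylsilyl)oxy]hexahydropyrano[3,2-b]pyran-2(3H)-one F5. Hydrogenolysis (H2, Pd/C) gives (3R,4S,4aS,6S,7R,8R,8aS)-7-hydroxy-3,4a,6,8-tetramethyl-4-[(triethylsilyl)oxy]hexahydropyrano[3,2-b]pyran-2(3H)-one F6. Esterification with 22 under the conditions of step 15 gives (3R,4S,4aS,6S,7R,8R,8aS)-3,4a,6,8-tetramethyl-2-oxo-4-[(triethylsilyl)oxy]octahydropyrano[3,2-b]pyran-7-yl (2E)-4-oxooct-2-enoate F7. HF·pyridine in THF at 0 °C removes the silyl group and gives 24.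

**Further compounds**

F1 | step 2 | (2S)-pent-4-en-2-ol | C[C@H](O)CC=C
F2 | step 2 | tert-butyldimethyl{[(2S)-pent-4-en-2-yl]oxy}silane | C[C@H](O[Si](C)(C)C(C)(C)C)CC=C
F3 | step 2 | (4S)-4-[(tert-butyldimethylsilyl)oxy]pentan-2-one | C[C@H](O[Si](C)(C)C(C)(C)C)CC(C)=O
F4 | step 2 | ethyl (6S)-6-[(tert-butyldimethylsilyl)oxy]-2,4-dioxoheptanoate | CCOC(=O)C(=O)CC(=O)C[C@H](C)O[Si](C)(C)C(C)(C)C
F5 | step 15 | (3R,4S,4aS,6S,7R,8R,8aS)-7-(benzyloxy)-3,4a,6,8-tetramethyl-4-[(triethylsilyl)oxy]hexahydropyrano[3,2-b]pyran-2(3H)-one | c1ccccc1CO[C@@H]1[C@@H](C)[C@@H]2OC(=O)[C@H](C)[C@H](O[Si](CC)(CC)CC)[C@@]2(C)O[C@H]1C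
F6 | step 15 | (3R,4S,4aS,6S,7R,8R,8aS)-7-hydroxy-3,4a,6,8-tetramethyl-4-[(triethylsilyl)oxy]hexahydropyrano[3,2-b]pyran-2(3H)-one | O[C@@H]1[C@@H](C)[C@@H]2OC(=O)[C@H](C)[C@H](O[Si](CC)(CC)CC)[C@@]2(C)O[C@H]1C
F7 | step 15 | (3R,4S,4aS,6S,7R,8R,8aS)-3,4a,6,8-tetramethyl-2-oxo-4-[(triethylsilyl)oxy]octahydropyrano[3,2-b]pyran-7-yl (2E)-4-oxooct-2-enoate | CCCCC(=O)/C=C/C(=O)O[C@@H]1[C@@H](C)[C@@H]2OC(=O)[C@H](C)[C@H](O[Si](CC)(CC)CC)[C@@]2(C)O[C@H]1C
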